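The rate constants were set for the occasion; what happens was integrated by code.

You stop the clock at 40 s, so the question is how far two catalysed steps in a row have got by then.

    D + E + Z → E + J (k1 = 7.53 /M²/s)
    L + G → G + Z (k2 = 16.2 /M/s)

| flask | L | D | G | E | time | remark |
|---|---|---|---|---|---|---|
| violet | 0.089 M | 2.50 equiv (fed, over 30 s) | 2.5 mol% | 15 mol% | 40 s | all else is in the flask from the start; the feed brings no volume worth counting |
| blue | 0.089 M | 2.50 equiv | 2.5 mol% | 15 mol% | 40 s | everything together at the start |
| ochre | 0.089 M (fed, over 30 s) | 2.50 equiv | 2.5 mol% | 15 mol% | 40 s | all else is in the flask from the start; the feed brings no volume worth counting |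

* which flask leads in amount of J, in percent of the L charged ("all alike" within 1.5 percentage points) (violet / blue / ochre / all alike)
* how much J is there at the end, in percent of the L charged: violet
* how much J is there at the end, in percent of the L charged: blue
* how much J is there at the end, in percent of the L charged: ochre

Look first for the concentrations in each rate that stay put. G comes out of its step unchanged, so [G] stays at its charge and L decays first order (pseudo-first-order). Its constant is kL, the rate constant of the L step times [G]:

kL = 0.0360 /s

Z looks the same if you hold D and E at their charges:

kZ = 0.0224 /s

Two first-order steps in a row have a standard formula, and for blue it gives: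

J = 31.0%

But D is consumed. That much J costs 12.4% of the D charge, so kZ sags slightly and I take this figure as a little high.

In ochre, L enters on average at mid-feed, so try the same formula with the clock shortened by 15.0 s:

J = 15.8%

You may object that the feed lasts 1.08 lifetimes of L, too long for a plain shift. Yet the shift leaves 40.6% of L where the feed integrated properly leaves 42.6%, so for L the shift will do.

In violet, kZ climbs with the feed. Its mean over the run is 0.0140 /s, which gives:

J = 21.6%

I take this as low: that mean counts the early seconds, when Z is still building, as heavily as the late ones, when the constant stands at kZ, above the mean. My order is still blue over violet, and violet over ochre.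

The forecast names blue, with 24.7% for violet, above my figure, 29.7% for blue, below my figure, and 15.8% for ochre: “Delaying L hurts most because it holds back the slower two-stage chain from the start”.

The simulation puts blue ahead, with 24.8% in violet, 29.4% in blue and 15.7% in ochre. In blue the L step had 18% of its turnover up to 40 s behind it at 4.00 s, while the Z step had 7.5% of its own at 8.00 s and reached half of that turnover at 24.3 s. At 40.0 s blue held 46.9% as Z, with 88% of its D left. The decay with kL leaves 23.7% of L there, and blue held 24%. In the neighbour of blue with 4.2 mol% of G, kL rescaled leaves 8.87%; that flask held 8.87% of L and 37.9% of J.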